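The reading at 2.0 min was what counted, so I turned each constant into a time at the charged amounts and asked which steps fitted inside it.

E 0.80 M (fed, over 25 s); G 0.80 mM; time 2.0 min; the fed solution adds 0.20 times the starting volume

    E + G ⇌ J + G, rate k1*[E]*[G] forward; the back reaction follows from the equilibrium constant (K1 = 3.3, k1 = 17 L mol⁻¹ s⁻¹)
    J + G ⇌ X + G, rate k2*[G]*[J] forward; the back reaction follows from the equilibrium constant (K2 = 0.42, k2 = 37 L mol⁻¹ s⁻¹)
    Z + G ⇌ E + G, rate k3*[G]*[Z] forward; the back reaction follows from the equilibrium constant (k3 = 6.9 L mol⁻¹ s⁻¹)
    E + G ⇌ E.G, settled at all times (K4 = 0.85 L mol⁻¹)
    X + G ⇌ Z + G, rate k5*[G]*[X] forward; the back reaction follows from the equilibrium constant (K5 = 0.98, k5 = 1.1 L mol⁻¹ s⁻¹)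

- at 2.0 min, what has stopped the reaction, if anything has (forward and back rates have come level / no working catalyst is left / it is still moving / all of E has reacted)
- conversion of E at 2.0 min
- amount of J at 2.0 min, in percent of the E charged
- amount of Z at 2.0 min, in percent of the E charged

- charges are per starting volume, the dose included; the dosed solution carries all of it
- the reaction counts as stopped when no species that holds the E changes by six tenths of a point or more over the second half of the time
- run time (flask): 2.0 min

| Step, forward rate alone | Half-life, G as charged | Against the reading |
|---|---|---|
| J to X | 0.39 min | well inside |
| E to J | 0.85 min | inside |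
| E to Z | 1.54 min | inside |
| X to Z | 13 min | far outside |

The binding of E to G sits above this ladder, being kept at balance throughout. The forward half-life of J to X is shorter than the time to the reading, while that of X to Z is far longer, so I treated E as draining through two routes, to J and to Z.

The balance of the whole round puts 14.2% of the material in E. For free G, written G_f, I diluted the charge by the feed and took E at half of its diluted charge, which gave G_f = 0.519 mM as an estimate. The two routes out of E have summed constants of 26.4 L mol⁻¹ s⁻¹.

I carried one quantity, τ_E, the relaxation time of E: the share of material outside E at balance, divided by that sum times G_f, which is 1.04 min. Counting from the middle of the feed, the flask had 1.79 min to run. That left E at 29.6%, a conversion of 70.4%. By this estimate E fell by 25 percentage points over the second half of the time, so I called the flask still moving. My reckoning went no further than E.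

The forecast's verdict was "it is still moving", with conversion 70%, J 33% and Z 23%, on this ground: “the slow X-to-Z step has not relaxed by 2 minutes and the mixture is still shifting”.

The simulation's verdict was "it is still moving", with conversion 69.5%, J 33.9% and Z 22.7%. The flask was caught in passage: left ten times as long, J rose to 46.8%, while Z came down to 19.4%, less than at the reading. At the reading, 1.72 τ_E had passed and E stood 16 points above its balance share. In the flask with the same charge read at 50 s, 0.599 τ_E put E at 61.3%, and it read 63.6%.

All constants are those of an exercise; the rest is arithmetic.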